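**Strategy.** The ten-membered ring (C1–C10, germacrane numbering) holds its C3 ketone between the C1=C2 (E) and C4=C5 (Z) olefins, so both ring bonds to C3 can be cut and C3 supplied as carbon monoxide. A carbonylative Stille macrocyclisation forms C3–C4 and C2–C3 and closes the carbocycle in one operation, as the last step. Its precursor is the complete trans-disubstituted α-methylene-γ-lactone carrying the C8 tiglate, a free C10 hydroxyl, a (Z)-C4 alkenyl iodide and an (E)-C2 alkenylstannane. Iodide and stannane are made on separate fragments and joined by a zinc Barbier allylation that creates C7–C8 and the methylene lactone.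

Key step: step 15

Remark (structures): the target is read as 6R,7R,8R,10R with 1E, 4Z and an E tiglate; the seco-iodide of the key step has the same spatial arrangement at all four centres (its C6 is named S only because iodine changes the CIP ranking), so no structure needs correction.
Remark (assumption): the zinc allylation of step 12 is assumed to pass through the closed chair transition state, which gives the 8S alcohol; the tiglate is therefore introduced with inversion.

**Fragment 1 (C8–C10, C1, C2, C14)**

Step 1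
Reactants: 1 (S)-2-methylglycidol; 2 vinylmagnesium bromide
Product: 3 (2R)-2-methylpent-4-ene-1,2-diol
Conditions: CH2=CHMgBr (3 equiv), CuI (10 mol%), THF, −40 to 0 °C; aq. NH4Cl
Reagents that add atoms: vinylmagnesium bromide (2), C=C[Mg]Br
Why: Copper-catalysed Grignard opening of the 2,2-disubstituted epoxide at its CH2 terminus (SN2) leaves the quaternary carbinol (C10) untouched, and the degenerate Payne shift of the alkoxide returns the same enantiomer, so C10 is taken over from 1.

Step 2
Reactants: 3 (2R)-2-methylpent-4-ene-1,2-diol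
Product: 4 (2R)-2-methyl-1,2-bis(triethylsilyloxy)pent-4-ene
Conditions: TESOTf (2.4 equiv), 2,6-lutidine, CH2Cl2, −78 to 0 °C
Reagents that add atoms: triethylsilyl trifluoromethanesulfonate, CC[Si](CC)(CC)OS(=O)(=O)C(F)(F)F
Why: Silyl triflate with a hindered pyridine base silylates both the primary and the tertiary hydroxyl (O-silylation).

Step 3
Reactants: 4 (2R)-2-methyl-1,2-bis(triethylsilyloxy)pent-4-ene
Product: 6 (2R)-2-methyl-2-(triethylsilyloxy)pent-4-enal, via alkoxysulfonium chloride 5 (not isolated)
Conditions: (COCl)2, DMSO, CH2Cl2, −78 to −40 °C; then Et3N, to 0 °C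
Reagents that add atoms: none
Why: Direct Swern oxidation of a primary triethylsilyl ether: the chlorosulfonium salt attacks only the unhindered primary ether, the tertiary ether survives, and the quaternary α-carbon cannot epimerise.

Step 4
Reactants: 6 (2R)-2-methyl-2-(triethylsilyloxy)pent-4-enal; 7 dimethyl (1-diazo-2-oxopropyl)phosphonate
Product: 8 (3R)-3-methyl-3-(triethylsilyloxy)hex-5-en-1-yne
Conditions: 7, K2CO3, MeOH, 0 °C to rt
Reagents that add atoms: dimethyl (1-diazo-2-oxopropyl)phosphonate (7), CC(=O)C(=[N+]=[N-])P(=O)(OC)OC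
Why: Seyferth–Gilbert homologation in the Ohira–Bestmann form converts the non-enolisable aldehyde into the terminal alkyne (C1≡C2) under carbonate/methanol, which a tertiary silyl ether tolerates.

Step 5
Reactants: 8 (3R)-3-methyl-3-(triethylsilyloxy)hex-5-en-1-yne
Product: 10 (3R)-3-methyl-3-(triethylsilyloxy)pent-4-ynal, via 1,2-diol 9 (not isolated)
Conditions: OsO4 (2 mol%), NaIO4, 2,6-lutidine, dioxane/H2O, rt
Reagents that add atoms: osmium tetroxide, O=[Os](=O)(=O)=O (oxygen donor, regenerated by sodium periodate, [Na+].[O-]I(=O)(=O)=O)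
Why: Lemieux–Johnson cleavage (dihydroxylation, then periodate) of the terminal alkene, which reacts with OsO4 far faster than the terminal alkyne, unmasks the C8 aldehyde.

Step 6
Reactants: 10 (3R)-3-methyl-3-(triethylsilyloxy)pent-4-ynal
Product: 11 (3R,4E)-3-methyl-5-(tributylstannyl)-3-(triethylsilyloxy)pent-4-enal
Conditions: Bu3SnH, PdCl2(PPh3)2 (2 mol%), THF, 0 °C
Reagents that add atoms: tributyltin hydride, CCCC[SnH](CCCC)CCCC
Why: Palladium-catalysed syn-hydrostannation of the terminal alkyne; the quaternary propargylic carbon directs tin to the terminal carbon, so the E-β-stannane should form, the aldehyde is not reduced, and no alkenyl iodide is yet present.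

**Fragment 2 (C4–C7, C11–C13, C15)**

Step 7
Reactants: 12 acrolein; 13 1-propynylmagnesium bromide
Product: 14 rac-hex-1-en-4-yn-3-ol
Conditions: THF, −78 to 0 °C; aq. NH4Cl
Reagents that add atoms: 1-propynylmagnesium bromide (13), CC#C[Mg]Br
Why: 1,2-Addition of an alkynyl Grignard reagent to the enal gives the C6 carbinol flanked by the future C7 vinyl and the C4–C5 alkyne.

Step 8
Reactants: 14 rac-hex-1-en-4-yn-3-ol
Product: 16 rac-(4Z)-5-iodohexa-1,4-dien-3-ol, via cyclic alkenylaluminate 15 (not isolated)
Conditions: NaAlH2(OCH2CH2OMe)2 (Red-Al), THF, 0 °C to rt; EtOAc; then I2, −78 °C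
Reagents that add atoms: iodine, [I][I]
Why: Hydroxyl-directed trans-hydroalumination of the propargylic alcohol puts aluminium on the distal carbon (C4) within a five-membered alkoxyaluminate, and iodinolysis with retention gives the Z iodoalkene (iodine cis to C6).

Step 9
Reactants: 16 rac-(4Z)-5-iodohexa-1,4-dien-3-ol
Product: 17 (3S,4Z)-5-iodohexa-1,4-dien-3-ol
Conditions: Novozym 435 (immobilised lipase B of Candida antarctica), vinyl acetate, hexane, 30 °C, to just past half conversion
Reagents that add atoms: none
Why: Lipase-catalysed kinetic resolution; by the Kazlauskas rule (vinyl as the medium group, iodopropenyl as the large group) the R alcohol is acetylated and the S alcohol, which becomes C6, should remain.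

Step 10
Reactants: 17 (3S,4Z)-5-iodohexa-1,4-dien-3-ol; 18 2-(bromomethyl)acrylic acid
Product: 19 (3S,4Z)-5-iodohexa-1,4-dien-3-yl 2-(bromomethyl)prop-2-enoate
Conditions: 18, DCC, DMAP (5 mol%), CH2Cl2, 0 °C
Reagents that add atoms: 2-(bromomethyl)acrylic acid (18), C=C(CBr)C(=O)O
Why: Steglich esterification at oxygen does not touch the C6–O bond, so the configuration is retained.

Step 11
Reactants: 19 (3S,4Z)-5-iodohexa-1,4-dien-3-yl 2-(bromomethyl)prop-2-enoate
Product: 20 (5S)-3-(bromomethyl)-5-[(1Z)-2-iodoprop-1-en-1-yl]furan-2(5H)-one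
Conditions: RuCl2(=CHPh)(H2IMes)(PCy3) (second-generation Grubbs catalyst, 5 mol%), toluene, 80 °C, 5 mM
Reagents that add atoms: none
Why: Ring-closing metathesis between the vinyl group and the 1,1-disubstituted acrylate closes the butenolide (C7=C11) with loss of ethene; the trisubstituted iodoalkene is inert to the ruthenium carbene.

**Union and end-game**

Step 12
Reactants: 20 (5S)-3-(bromomethyl)-5-[(1Z)-2-iodoprop-1-en-1-yl]furan-2(5H)-one; 11 (3R,4E)-3-methyl-5-(tributylstannyl)-3-(triethylsilyloxy)pent-4-enal
Product: 22 (4R,5S)-4-[(1S,3R,4E)-1-hydroxy-3-methyl-5-(tributylstannyl)-3-(triethylsilyloxy)pent-4-en-1-yl]-5-[(1Z)-2-iodoprop-1-en-1-yl]-3-methylideneoxolan-2-one, via allylzinc bromide 21 (not isolated)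
Conditions: Zn dust, THF/sat. aq. NH4Cl (3:1), 0 °C to rt
Reagents that add atoms: none
Why: Zinc Barbier allylation with allylic transposition (SE2′) forms C7–C8 and the exocyclic methylene at once; C7 is attacked anti to the C6 substituent (trans lactone) and, because the ring holds C6 trans to the CH2Zn terminus, the closed chair transition state with the aldehyde residue equatorial should set C8 as S, while the near-neutral medium spares alkenyl iodide, alkenylstannane and silyl ether.

Step 13
Reactants: 22 (the 8S alcohol of step 12); 23 tiglic acid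
Product: 24 (1R,3R,4E)-1-{(2S,3R)-2-[(1Z)-2-iodoprop-1-en-1-yl]-4-methylidene-5-oxooxolan-3-yl}-3-methyl-5-(tributylstannyl)-3-(triethylsilyloxy)pent-4-en-1-yl (2E)-2-methylbut-2-enoate
Conditions: 23, PPh3, DIAD, toluene, 0 °C to rt (DIAD added last)
Reagents that add atoms: tiglic acid (23), C/C=C(\C)C(=O)O
Why: Mitsunobu esterification: tiglate displaces the C8 oxyphosphonium by SN2, which installs the ester and inverts C8 from S to the required R in one operation; the tertiary C10 oxygen is silylated and cannot compete.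

Step 14
Reactants: 24 (the C10 triethylsilyl ether of the seco-lactone)
Product: 25 (1R,3R,4E)-3-hydroxy-1-{(2S,3R)-2-[(1Z)-2-iodoprop-1-en-1-yl]-4-methylidene-5-oxooxolan-3-yl}-3-methyl-5-(tributylstannyl)pent-4-en-1-yl (2E)-2-methylbut-2-enoate
Conditions: HF·pyridine, excess pyridine, THF, 0 °C to rt
Reagents that add atoms: none
Why: Fluoride cleavage of the tertiary silyl ether; the pyridine buffer should prevent protodestannylation and is too weakly basic to add to the methylene lactone.

Step 15
Reactants: 25 (seco-lactone with C4 iodide and C2 stannane); 26 carbon monoxide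
Product: 27 eupaheliangolide A
Conditions: Pd2(dba)3 (10 mol%), AsPh3 (40 mol%), CO (1 atm), NMP, 45 °C, syringe-pump addition to 2 mM
Reagents that add atoms: carbon monoxide (26), [C-]#[O+]
Why: Zerovalent palladium adds oxidatively to the C4–I bond, CO inserts to give the C3 acylpalladium (C3–C4 formed), the C2 stannane transmetalates, and reductive elimination from the eleven-membered acyl(alkenyl)palladacycle forms C2–C3. The closest known reaction type is the carbonylative Stille coupling of alkenyl iodides with alkenylstannanes to divinyl ketones, which is established for macrocyclic closures. The ten-membered ring C1–C10 closes by that reductive elimination (contraction from eleven to ten atoms), helped by the Z C4=C5 olefin and the lactone, which hold C4 and the stannane-bearing chain on the same side, and by high dilution. No stereocentre is formed, and C6, C7, C8 and C10 are untouched under the neutral conditions. The step needs CO insertion before transmetalation and retention of both olefin geometries: the weakly donating AsPh3 under CO makes insertion fast, direct coupling would give a strained nine-membered diene, and both elementary Stille steps retain configuration at sp2 carbon. The free C10 hydroxyl, the tiglate and the α-methylene lactone are spectators, and slow addition keeps the stannane concentration low against oligomerisation.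

**Compound list**

1 | (S)-2-methylglycidol | OC[C@@]1(C)CO1 | starting material
2 | vinylmagnesium bromide | C=C[Mg]Br | starting material
3 | (2R)-2-methylpent-4-ene-1,2-diol | OC[C@@](O)(C)CC=C | intermediate
4 | (2R)-2-methyl-1,2-bis(triethylsilyloxy)pent-4-ene | CC[Si](CC)(CC)OC[C@@](O[Si](CC)(CC)CC)(C)CC=C | intermediate
5 | dimethyl{[(2R)-2-methyl-2-(triethylsilyloxy)pent-4-en-1-yl]oxy}sulfonium chloride (not isolated) | C[S+](C)OC[C@@](O[Si](CC)(CC)CC)(C)CC=C.[Cl-] | intermediate
6 | (2R)-2-methyl-2-(triethylsilyloxy)pent-4-enal | O=C[C@@](O[Si](CC)(CC)CC)(C)CC=C | intermediate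
7 | dimethyl (1-diazo-2-oxopropyl)phosphonate | CC(=O)C(=[N+]=[N-])P(=O)(OC)OC | starting material
8 | (3R)-3-methyl-3-(triethylsilyloxy)hex-5-en-1-yne | C#C[C@@](O[Si](CC)(CC)CC)(C)CC=C | intermediate
9 | (4R)-4-methyl-4-(triethylsilyloxy)hex-5-yne-1,2-diol, both C2 epimers (not isolated) | OCC(O)C[C@@](C)(O[Si](CC)(CC)CC)C#C | intermediate
10 | (3R)-3-methyl-3-(triethylsilyloxy)pent-4-ynal | O=CC[C@@](C)(O[Si](CC)(CC)CC)C#C | intermediate
11 | (3R,4E)-3-methyl-5-(tributylstannyl)-3-(triethylsilyloxy)pent-4-enal | O=CC[C@@](C)(O[Si](CC)(CC)CC)/C=C/[Sn](CCCC)(CCCC)CCCC | intermediate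
12 | acrolein | C=CC=O | starting material
13 | 1-propynylmagnesium bromide | CC#C[Mg]Br | starting material
14 | rac-hex-1-en-4-yn-3-ol | C=CC(O)C#CC | intermediate
15 | sodium 2,2-bis(2-methoxyethoxy)-3-methyl-5-vinyl-2,5-dihydro-1,2-oxaalumol-2-uide, racemic (not isolated) | C=CC1C=C(C)[Al-](OCCOC)(OCCOC)O1.[Na+] | intermediate
16 | rac-(4Z)-5-iodohexa-1,4-dien-3-ol | C=CC(O)/C=C(/C)I | intermediate
17 | (3S,4Z)-5-iodohexa-1,4-dien-3-ol | C=C[C@H](O)/C=C(/C)I | intermediate
18 | 2-(bromomethyl)acrylic acid | C=C(CBr)C(=O)O | starting material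
19 | (3S,4Z)-5-iodohexa-1,4-dien-3-yl 2-(bromomethyl)prop-2-enoate | C=C[C@H](OC(=O)C(=C)CBr)/C=C(/C)I | intermediate
20 | (5S)-3-(bromomethyl)-5-[(1Z)-2-iodoprop-1-en-1-yl]furan-2(5H)-one | O=C1O[C@H](/C=C(/C)I)C=C1CBr | intermediate
21 | {(5S)-5-[(1Z)-2-iodoprop-1-en-1-yl]-2-oxo-2,5-dihydrofuran-3-yl}methylzinc bromide (not isolated) | O=C1O[C@H](/C=C(/C)I)C=C1C[Zn]Br | intermediate
22 | (4R,5S)-4-[(1S,3R,4E)-1-hydroxy-3-methyl-5-(tributylstannyl)-3-(triethylsilyloxy)pent-4-en-1-yl]-5-[(1Z)-2-iodoprop-1-en-1-yl]-3-methylideneoxolan-2-one | C=C1C(=O)O[C@H](/C=C(/C)I)[C@H]1[C@@H](O)C[C@@](C)(O[Si](CC)(CC)CC)/C=C/[Sn](CCCC)(CCCC)CCCC | intermediate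
23 | tiglic acid | C/C=C(\C)C(=O)O | starting material
24 | (1R,3R,4E)-1-{(2S,3R)-2-[(1Z)-2-iodoprop-1-en-1-yl]-4-methylidene-5-oxooxolan-3-yl}-3-methyl-5-(tributylstannyl)-3-(triethylsilyloxy)pent-4-en-1-yl (2E)-2-methylbut-2-enoate | C=C1C(=O)O[C@H](/C=C(/C)I)[C@H]1[C@H](OC(=O)/C(C)=C/C)C[C@@](C)(O[Si](CC)(CC)CC)/C=C/[Sn](CCCC)(CCCC)CCCC | intermediate
25 | (1R,3R,4E)-3-hydroxy-1-{(2S,3R)-2-[(1Z)-2-iodoprop-1-en-1-yl]-4-methylidene-5-oxooxolan-3-yl}-3-methyl-5-(tributylstannyl)pent-4-en-1-yl (2E)-2-methylbut-2-enoate | C=C1C(=O)O[C@H](/C=C(/C)I)[C@H]1[C@H](OC(=O)/C(C)=C/C)C[C@@](C)(O)/C=C/[Sn](CCCC)(CCCC)CCCC | intermediate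
26 | carbon monoxide | [C-]#[O+] | starting material
27 | eupaheliangolide A | C=C1C(=O)O[C@@H]2/C=C(/C)C(=O)/C=C/[C@](C)(O)C[C@@H](OC(=O)/C(C)=C/C)[C@@H]12 | target

**Step count.** 15 steps in total. The longest linear sequence is 10 steps (steps 1–6, then 12–15) from (S)-2-methylglycidol; the second branch (steps 7–11) joins at step 12.

**Steps most likely to fail**

Step 15. The acylpalladium may be captured by the stannane of a second molecule (oligomerisation), may add across the C11=C13 methylene, or the stannane end may be lost by protodestannylation before the strained ring closes. Fallback, from 25: reductive carbonylation (CO, Bu3SnH by slow addition, Pd(PPh3)4, THF, 50 °C) intercepts the same acylpalladium with hydride and should give the Z-enal stannane F1. Iododestannylation (I2, CH2Cl2, 0 °C) then gives the enal E-alkenyl iodide F2. A Nozaki–Hiyama–Kishi ring closure (CrCl2, catalytic NiCl2, DMSO/THF, high dilution) forms C2–C3 and gives the ten-membered C3 carbinols F3, both epimers of which converge on Dess–Martin oxidation to 27. C3 still comes from CO, but the ring is closed by a chromium-mediated carbonyl addition.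

Step 13. The hindered C8 oxyphosphonium may eliminate toward C7=C8 or resist displacement by the weakly acidic tiglic acid. Fallback, from 22: sulfonylation (Tf2O, 2,6-lutidine, CH2Cl2, −78 °C) gives the C8 triflate F4, and displacement with caesium (E)-2-methylbut-2-enoate (from 23 and Cs2CO3) and 18-crown-6 in toluene at 0 °C gives 24 with inversion; activation and displacement are thereby separated.

Step 12. The addition may proceed through an open rather than a closed transition state, so that the aldehyde face and hence C8 come out opposite to the prediction, or the zinc alkoxide may attack C12 and move the lactone from O6 to O8. Fallback, from 20 and 11: if the 8R alcohol F5 is what forms, it is isolated and acylated with retention (23, 2,4,6-trichlorobenzoyl chloride, Et3N, DMAP, toluene: Yamaguchi mixed anhydride), which joins the route at 24 and drops the inversion step; short contact times and immediate acylation also limit lactone migration.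

**Further compounds**

F1 | step 15 | (1R,3R,4E)-3-hydroxy-3-methyl-1-{(2R,3R)-4-methylidene-2-[(1Z)-2-methyl-3-oxoprop-1-en-1-yl]-5-oxooxolan-3-yl}-5-(tributylstannyl)pent-4-en-1-yl (2E)-2-methylbut-2-enoate | C=C1C(=O)O[C@H](/C=C(/C)C=O)[C@H]1[C@H](OC(=O)/C(C)=C/C)C[C@@](C)(O)/C=C/[Sn](CCCC)(CCCC)CCCC
F2 | step 15 | (1R,3R,4E)-3-hydroxy-5-iodo-3-methyl-1-{(2R,3R)-4-methylidene-2-[(1Z)-2-methyl-3-oxoprop-1-en-1-yl]-5-oxooxolan-3-yl}pent-4-en-1-yl (2E)-2-methylbut-2-enoate | C=C1C(=O)O[C@H](/C=C(/C)C=O)[C@H]1[C@H](OC(=O)/C(C)=C/C)C[C@@](C)(O)/C=C/I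
F3 | step 15 | 3-deoxo-3-hydroxy-eupaheliangolide A (C3 epimers) | C=C1C(=O)O[C@@H]2/C=C(/C)C(O)/C=C/[C@](C)(O)C[C@@H](OC(=O)/C(C)=C/C)[C@@H]12
F4 | step 13 | C8 trifluoromethanesulfonate of 22 | C=C1C(=O)O[C@H](/C=C(/C)I)[C@H]1[C@@H](OS(=O)(=O)C(F)(F)F)C[C@@](C)(O[Si](CC)(CC)CC)/C=C/[Sn](CCCC)(CCCC)CCCC
F5 | step 12 | (4R,5S)-4-[(1R,3R,4E)-1-hydroxy-3-methyl-5-(tributylstannyl)-3-(triethylsilyloxy)pent-4-en-1-yl]-5-[(1Z)-2-iodoprop-1-en-1-yl]-3-methylideneoxolan-2-one (C8 epimer of 22) | C=C1C(=O)O[C@H](/C=C(/C)I)[C@H]1[C@H](O)C[C@@](C)(O[Si](CC)(CC)CC)/C=C/[Sn](CCCC)(CCCC)CCCC
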